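The plan takes the C7–C8 single bond back to the C7=C8 double bond of a flat, achiral (E)-aryl enol ether, ArCH=C(CH3)OAr′. In this precursor the congested C8–O bond to the 2,6-dimethoxyphenyl ring is already in place, having been made at sp2 carbon. One reagent-controlled suprafacial hydroboration–oxidation then sets both stereocentres as a group. The alkene geometry fixes threo, and the isopinocampheyl group fixes 7R,8R. The step exploits the fact that the 3,4,5-trimethoxyphenyl ring on C7 and the aryloxy oxygen on C8 polarise this alkene in the same sense, so that boron, and later oxygen, goes to C7 only.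

Key step: step 4

Remark: neolignan numbering is used (C7 = benzylic carbon bearing OAc, C8 = carbon bearing the aryloxy group, C9 = methyl). The given SMILES corresponds to the (7R,8R) isomer, which is threo, with an E alkene in the side chain.

Step 1
Reactants: 1 5-iodo-1,2,3-trimethoxybenzene; 2 propyne
Product: 3 1,2,3-trimethoxy-5-(prop-1-yn-1-yl)benzene
Conditions: PdCl2(PPh3)2 (2 mol %), CuI (4 mol %), Et3N, propyne (solution in THF), sealed vessel, rt
Reagents that add atoms: none
Why: Sonogashira coupling of an aryl iodide with a terminal alkyne runs at room temperature, and no other group of 1 reacts with Pd(0)/Cu(I).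

Step 2
Reactants: 3 1,2,3-trimethoxy-5-(prop-1-yn-1-yl)benzene
Product: 4 (Z)-4,4,5,5-tetramethyl-2-[1-(3,4,5-trimethoxyphenyl)prop-1-en-2-yl]-1,3,2-dioxaborolane (aryl ring cis to methyl, H-7 cis to boron)
Conditions: CuCl (5 mol %), P(p-tol)3 (6 mol %), NaOt-Bu (10 mol %), B2pin2 (1.1 equiv), MeOH (2 equiv), THF, rt
Reagents that add atoms: bis(pinacolato)diboron, CC1(C)OB(OC1(C)C)B1OC(C)(C)C(C)(C)O1
Why: Copper-catalysed formal hydroboration (syn borylcupration, then protonation of the C–Cu bond by MeOH) places copper on the aryl-stabilised C7 and boron on C8, so that H and Bpin end up cis and the Z boronate should form.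

Step 3
Reactants: 4 (Z)-alkenyl pinacol boronate; 5 4-bromo-2,6-dimethoxyphenol
Product: 6 (E)-5-[2-(4-bromo-2,6-dimethoxyphenoxy)prop-1-en-1-yl]-1,2,3-trimethoxybenzene (aryl ring cis to methyl, trans to the aryloxy group)
Conditions: Cu(OAc)2 (2 equiv), Et3N (4 equiv), 4 Å MS, CH2Cl2, argon, rt; chromatography on Et3N-deactivated silica
Reagents that add atoms: none
Why: In this Chan–Lam–Evans coupling, transmetalation of the alkenyl group to Cu(II), oxidation to Cu(III) by the second equivalent and C–O reductive elimination proceed with retention of alkene geometry, di-ortho-substituted phenols are tolerated by this reaction type, and the aryl bromide is inert to Cu(II).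

Step 4
Reactants: 6 (E)-aryl enol ether
Product: 8 (1R,2R)-2-(4-bromo-2,6-dimethoxyphenoxy)-1-(3,4,5-trimethoxyphenyl)propan-1-ol, via benzylic isopinocampheylborane 7 (not isolated)
Conditions: (IpcBH2)2·TMEDA [from (−)-α-pinene], BF3·OEt2, THF, rt, filter; 6, THF, −25 → 0 °C; MeOH; 30% H2O2, pH 7 buffer, 0 °C → rt
Reagents that add atoms: hydrogen peroxide, OO (gives the oxygen on C7); monoisopinocampheylborane from (−)-α-pinene, B[C@H]1C[C@H]2C[C@@H]([C@@H]1C)C2(C)C (its boron and Ipc group stay only in 7; 8 keeps its hydrogen on C8)
Why: Brown asymmetric hydroboration followed by oxidation: the B–H bond adds across C7=C8 through a concerted four-centre transition state, so that boron (on C7) and hydrogen (on C8) arrive on the same face, and the C7–B bond is then replaced by C7–O with retention. The closest known reaction type is the hydroboration of acyclic trisubstituted enol ethers and of aryl-substituted trisubstituted alkenes with α-pinene-derived boranes, and no ring is closed. Regioselectivity is secured three times over by the substrate, because donation from the oxygen on C8 makes C7 the nucleophilic and C8 the hydride-accepting carbon, C7 is the less substituted terminus, and C7 is benzylic. The relative configuration is controlled by the E geometry of 6 alone, since with the aryl ring cis to CH3 and H-7 cis to OAr′ a suprafacial addition can only give the threo (7R,8R)/(7S,8S) pair. The absolute configuration of C7, and through it of C8, is controlled by the isopinocampheyl group: the reagent from (+)-α-pinene is known to give S carbinol centres with trans-disubstituted and trisubstituted alkenes of the same priority pattern (OH > Cβ > substituent > H), so the reagent from (−)-α-pinene should attack the face that leads to 7R,8R. The step also needs the β-aryloxyborane 7 to outlive β-elimination, which the low temperature, the removal of all BF3 as its insoluble TMEDA adduct and the buffered oxidation should secure.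

Step 5
Reactants: 8 (1R,2R)-alcohol
Product: 9 (1R,2R)-2-(4-bromo-2,6-dimethoxyphenoxy)-1-(3,4,5-trimethoxyphenyl)propyl acetate
Conditions: Ac2O, pyridine, DMAP (cat.), CH2Cl2, 0 °C → rt
Reagents that add atoms: acetic anhydride, CC(=O)OC(C)=O
Why: DMAP-catalysed acylation of the only hydroxy group breaks no C–O bond at C7 or C8, so both stereocentres are kept, and the acetate is placed before any primary alcohol exists in the molecule.

Step 6
Reactants: 10 prop-2-yn-1-ol; 11 tributyltin hydride
Product: 12 (E)-3-(tributylstannyl)prop-2-en-1-ol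
Conditions: AIBN (cat.), neat, 80 °C; chromatography
Reagents that add atoms: none
Why: Radical hydrostannation of a terminal alkyne under thermodynamic control should favour the E β-stannane, because reversible addition of the stannyl radical equilibrates the isomers, and the minor isomers are removed by chromatography.

Step 7
Reactants: 9 (1R,2R)-bromo acetate; 12 (E)-3-(tributylstannyl)prop-2-en-1-ol
Product: 13 (1R,2R)-2-{4-[(E)-3-hydroxyprop-1-en-1-yl]-2,6-dimethoxyphenoxy}-1-(3,4,5-trimethoxyphenyl)propyl acetate (target)
Conditions: Pd[P(t-Bu)3]2 (5 mol %), CsF (2.2 equiv), dioxane, rt → 50 °C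
Reagents that add atoms: none
Why: Stille coupling with an electron-rich bulky phosphine and fluoride activation couples even electron-rich aryl bromides near room temperature with retention of the alkene geometry, and the mild medium should leave the C7 acetate, the free allylic alcohol and both stereocentres untouched.

Compound list
1 | 5-iodo-1,2,3-trimethoxybenzene | COc1cc(I)cc(OC)c1OC | starting material
2 | propyne | CC#C | starting material
3 | 1,2,3-trimethoxy-5-(prop-1-yn-1-yl)benzene | COc1cc(C#CC)cc(OC)c1OC | intermediate
4 | (Z)-4,4,5,5-tetramethyl-2-[1-(3,4,5-trimethoxyphenyl)prop-1-en-2-yl]-1,3,2-dioxaborolane | COc1cc(/C=C(\C)B2OC(C)(C)C(C)(C)O2)cc(OC)c1OC | intermediate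
5 | 4-bromo-2,6-dimethoxyphenol | COc1cc(Br)cc(OC)c1O | starting material
6 | (E)-5-[2-(4-bromo-2,6-dimethoxyphenoxy)prop-1-en-1-yl]-1,2,3-trimethoxybenzene | COc1cc(/C=C(\C)Oc2c(OC)cc(Br)cc2OC)cc(OC)c1OC | intermediate
7 | [(1R,2R)-2-(4-bromo-2,6-dimethoxyphenoxy)-1-(3,4,5-trimethoxyphenyl)propyl](isopinocampheyl)borane, Ipc from (−)-α-pinene | COc1cc([C@@H](B[C@H]3C[C@H]4C[C@@H]([C@@H]3C)C4(C)C)[C@@H](C)Oc2c(OC)cc(Br)cc2OC)cc(OC)c1OC | intermediate
8 | (1R,2R)-2-(4-bromo-2,6-dimethoxyphenoxy)-1-(3,4,5-trimethoxyphenyl)propan-1-ol | COc1cc([C@@H](O)[C@@H](C)Oc2c(OC)cc(Br)cc2OC)cc(OC)c1OC | intermediate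
9 | (1R,2R)-2-(4-bromo-2,6-dimethoxyphenoxy)-1-(3,4,5-trimethoxyphenyl)propyl acetate | COc1cc([C@@H](OC(C)=O)[C@@H](C)Oc2c(OC)cc(Br)cc2OC)cc(OC)c1OC | intermediate
10 | prop-2-yn-1-ol | C#CCO | starting material
11 | tributyltin hydride | CCCC[SnH](CCCC)CCCC | starting material
12 | (E)-3-(tributylstannyl)prop-2-en-1-ol | CCCC[Sn](CCCC)(CCCC)/C=C/CO | intermediate
13 | (1R,2R)-2-{4-[(E)-3-hydroxyprop-1-en-1-yl]-2,6-dimethoxyphenoxy}-1-(3,4,5-trimethoxyphenyl)propyl acetate | COc1cc([C@@H](OC(C)=O)[C@@H](C)Oc2c(OC)cc(/C=C/CO)cc2OC)cc(OC)c1OC | target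

Total step count: 7
Longest linear sequence: 6 (steps 1–5 and 7)

Steps most likely to fail

Step 4. Three things may go wrong:
- The borane may show poor or reversed facial selectivity on an alkene whose C7 substituent is a large aryl ring.
- Addition to the hindered trisubstituted alkene may be sluggish.
- Boron and aryloxide may undergo β-elimination before the oxidation.

The fallback gives up the alkene addition and takes C8 from the chiral pool. It sets out from 5 and comes back at 8. Mitsunobu reaction of 5 with commercial ethyl (S)-lactate (PPh3, DIAD, THF, inversion) should give ethyl (R)-2-(4-bromo-2,6-dimethoxyphenoxy)propanoate F1. Treatment with MeNH(OMe)·HCl and i-PrMgCl at −20 °C converts it into (R)-2-(4-bromo-2,6-dimethoxyphenoxy)-N-methoxy-N-methylpropanamide F2. Commercial 3,4,5-trimethoxyphenylmagnesium bromide then gives (R)-2-(4-bromo-2,6-dimethoxyphenoxy)-1-(3,4,5-trimethoxyphenyl)propan-1-one F3. Reduction with L-Selectride at −78 °C under Felkin–Anh control, with hydride entering anti to the aryloxy group, should give threo 8.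

Step 3. Transmetalation of the hindered pinacol boronate may be slow, which would leave room for protodeboronation and for oxidative degradation of the electron-rich phenol by Cu(II). The fallback reverses the role of the alkenyl partner and avoids any oxidant. It sets out from 4 and comes back at 6. Iododeboronation (aq NaOH, then I2, THF, retention) should give (E)-5-(2-iodoprop-1-en-1-yl)-1,2,3-trimethoxybenzene F4. This iodide is joined to 5 by an Ullmann-type vinylation (CuI, N,N-dimethylglycine, Cs2CO3, dioxane, 80 °C), which is also stereoretentive.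

Step 7. Oxidative addition into the electron-rich aryl bromide may be slow, the stannane may undergo protodestannylation, or fluoride may induce acetyl transfer from O7 to the newly introduced primary alcohol. The fallback installs the side chain before the acetate and masks its oxygen. It sets out from 8 and comes back at 13. Suzuki–Miyaura coupling of 8 with commercial (E)-3-(tert-butyldimethylsilyloxy)prop-1-enylboronic acid pinacol ester (Pd(dppf)Cl2, K2CO3, dioxane/H2O, 80 °C) should give (1R,2R)-2-{4-[(E)-3-(tert-butyldimethylsilyloxy)prop-1-en-1-yl]-2,6-dimethoxyphenoxy}-1-(3,4,5-trimethoxyphenyl)propan-1-ol F5. Acetylation (Ac2O, pyridine, DMAP) gives the corresponding (1R,2R)-silyl ether acetate F6. HF·pyridine in THF at 0 °C removes the silyl group without touching the acetate and gives 13.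

Further compounds
F1 | step 4 | ethyl (R)-2-(4-bromo-2,6-dimethoxyphenoxy)propanoate | CCOC(=O)[C@@H](C)Oc1c(OC)cc(Br)cc1OC
F2 | step 4 | (R)-2-(4-bromo-2,6-dimethoxyphenoxy)-N-methoxy-N-methylpropanamide | CON(C)C(=O)[C@@H](C)Oc1c(OC)cc(Br)cc1OC
F3 | step 4 | (R)-2-(4-bromo-2,6-dimethoxyphenoxy)-1-(3,4,5-trimethoxyphenyl)propan-1-one | COc1cc(C(=O)[C@@H](C)Oc2c(OC)cc(Br)cc2OC)cc(OC)c1OC
F4 | step 3 | (E)-5-(2-iodoprop-1-en-1-yl)-1,2,3-trimethoxybenzene | COc1cc(/C=C(\C)I)cc(OC)c1OC
F5 | step 7 | (1R,2R)-2-{4-[(E)-3-(tert-butyldimethylsilyloxy)prop-1-en-1-yl]-2,6-dimethoxyphenoxy}-1-(3,4,5-trimethoxyphenyl)propan-1-ol | COc1cc([C@@H](O)[C@@H](C)Oc2c(OC)cc(/C=C/CO[Si](C)(C)C(C)(C)C)cc2OC)cc(OC)c1OC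
F6 | step 7 | (1R,2R)-2-{4-[(E)-3-(tert-butyldimethylsilyloxy)prop-1-en-1-yl]-2,6-dimethoxyphenoxy}-1-(3,4,5-trimethoxyphenyl)propyl acetate | COc1cc([C@@H](OC(C)=O)[C@@H](C)Oc2c(OC)cc(/C=C/CO[Si](C)(C)C(C)(C)C)cc2OC)cc(OC)c1OC
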